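## Structural features

1. The target is a flavonol. Benzenoid ring A is fused along C4a–C8a to the 3-hydroxy-4-pyranone ring C, and ring C carries the 4-hydroxy-3-methoxyphenyl ring B at C2.
2. There is no stereocentre and no hindered axis, so the problem is one of regiochemistry and of telling oxygen atoms apart.
3. Ring A is a C-acylated 2-methoxyphloroglucinol with five of six carbons substituted (C4a acyl, C5 OH, C7 prenyloxy, C8 OMe, C8a O1), and its three phenolic oxygens end in three different states.
4. C4a stands between two oxygen-bearing carbons, C5 and C8a. A closure of ring C at the heteroatom can therefore use either oxygen and give the 8-methoxy or the 6-methoxy isomer, and acid can interconvert the two by ring opening.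
5. The fragile groups are the prenyl ether at O7 (cleaved or cyclised by acids and Lewis acids, lost under hydrogenolysis, epoxidised by electrophilic oxidants, rearranged on heating) and the 3-hydroxy-4-pyranone (degraded by strong base in air).
6. Four hydroxyl groups of similar acidity (O3, O5, O7, O4') have to be distinguished so that only O7 is alkylated.
7. The real difficulty is to build the fully substituted ring C on the correct side of ring A and then to address O7 alone.
8. The key step exploits two facts. O1 on C8a has only one free ortho carbon, C4a, because the other one, C8, carries the methoxy group. C4a is also ortho to O5 and para to O7. An aryl enol ether made at O1 can therefore be acylated only, and easily, at C4a, so closing ring C at the C4–C4a bond fixes the 8-methoxy pattern.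

## Logic of the disconnections

**18 to 17.** The three O–acetyl bonds at O3, O5 and O4' are cut. The last step must spare the prenyl ether, which leaves only a mild nucleophilic deacylation. The skeleton is unchanged, but three acidic hydroxyl groups are silenced for the step before. The forward step must avoid strong base and air.

**17 to 15.** The O7–CH2 bond of the prenyl ether is cut. Prenyl goes on after every acidic, reductive and oxidising operation, because it survives none of them. The precursor is a uniformly protected tetraacetate. The forward step must single out O7 among four acetates. The 7-acetate is para to the C4a–C4=O unit, so its phenoxide is the best leaving group.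

**15 to 13.** The acetyl groups are exchanged for benzyl at O5, O7 and O4' and for hydrogen at O3. Benzyl ethers tolerate butyllithium, carbonate, hydroxide, acid anhydride and dioxirane, which acetates do not. Hydrogenolysis must come before any alkene is present.

**13 to 11.** The C3–O bond is cut. This turns the flavonol into a flavone, whose three-carbon unit is a plain propiolate. The forward step must oxidise C2=C3 in the presence of three electron-rich rings.

**11 to 9 (key).** The C4–C4a bond is cut. In one sentence, ring C of 11 is closed at carbon by intramolecular Friedel–Crafts acylation of the aryl enol ether acid 9, in which O1–C2 already exists. The tricycle falls back to two benzenoid halves joined by a single ether oxygen. No ring A ketone and no ortho-hydroxy/ortho'-oxygen ambiguity remain. The forward step needs an acyl activation mild enough for benzyl ethers and for the enol ether.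

**9 to 3 + 7.** The O1–C2 bond is cut. This is the convergent junction of two pieces of similar size. The forward step is the addition of one phenol oxygen to an ynoate with 100% atom economy, followed by ester hydrolysis. It demands O-attack rather than C-attack of an electron-rich phenoxide on a donor-deactivated acceptor.

**7 to 4 (through 5).** The C3–C4 bond (alkyne to ester carbon) and the C2–C3 triple bond are cut. The aldehyde carbon of 4 becomes C2, one carbon is added as C3, and the ester carbon becomes C4. Only standard homologation is required.

**3 to 1 (through 2).** The C8–O bond is cut. This reveals a phenol with a mirror plane whose two ortho carbons are equivalent, so functionalisation ortho to the free hydroxyl has only one ortho outcome. That hydroxyl is thereby defined as O1. The forward steps need ortho over para selectivity and a carbon–oxygen coupling at a crowded carbon.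

## Other disconnections considered

**Alternative 1:** This is the first plan that comes to mind.
- Cut: O1–C2 and C3–O together.
- Forward: Claisen–Schmidt condensation of the acetophenone A2 with 4 gives the chalcone A1. Algar–Flynn–Oyamada oxidation (alkaline H2O2) then closes ring C at the heteroatom.
- Grounds against it:
  - The 6'-benzyloxy group of A1 (the future O5) twists the enone out of the plane of ring A. It also crowds the β-carbon, so the phenoxide should attack the α-carbon of the epoxide or enone (5-exo) and lead towards aurones.
  - A2 itself needs a C-acylation of ring A that must choose between two carbons, each activated by three oxygens.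
  - The longest linear sequence would not be shorter, and the step that carries the strategy is the one the substitution pattern opposes.

**Alternative 2:**
- Cut: O1–C2 and C2–C3.
- Forward: O-aroylation of an ω-benzyloxy ketone of ring A, Baker–Venkataraman acyl shift to the 1,3-diketone A3, then acid cyclodehydration at the heteroatom.
- Grounds against it:
  - The ω-oxygenated ketone costs extra steps beyond A2.
  - The acid closure acts on a ketone flanked by O1 and by a peri benzyl ether that acid removes easily. Once O5 is free, ring opening and reclosure (Wessely–Moser equilibration) can move the methoxy group from C8 to C6.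
  - The chosen plan cannot suffer this, because O1 is tied to C2 before the ketone exists.

**Alternative 3:**
- Cut: C2–C1'.
- Forward: direct C2–H arylation of the 3-benzyloxychromone A4 with the boronic acid A5 under Pd(OAc)2 and an oxidant (oxidative Heck type, divalent palladium).
- Grounds against it:
  - The union is convergent, but it leaves the real problem untouched. A4 still needs the ring A ketone, a one-carbon unit and a C3 oxidation.
  - Carbopalladation places palladium on C3, which bears the benzyloxy group and no hydrogen. The only β-hydrogen (on C2) is anti to the metal, so turnover depends on epimerisation through an oxygen-bound enolate.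
  - Protonation to the flavanone is the likely escape.
  - More steps and a weaker key step result.

Key step: step 6

Remark: flavonoid numbering (O1, C2 to C8a, primed numbers for ring B) is used for all intermediates, also before ring C exists.

Assumption: 1 and 4 are taken as catalogue compounds. The target has no stereocentre, so the only stereochemical element of the route is the alkene geometry of 8 to 10.

## Steps

**Step 1**
Reactants: 1 3,5-bis(benzyloxy)phenol
Product: 2 3,5-bis(benzyloxy)-2-bromophenol
Conditions: NBS (1.0 equiv), i-Pr2NH (0.1 equiv), CH2Cl2, −78 to 0 °C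
Reagents that add atoms: N-bromosuccinimide, O=C1CCC(=O)N1Br
Why: Amine-modulated NBS bromination of a phenol, which is ortho-selective; the two ortho carbons of 1 are equivalent through its mirror plane, so either attack gives 2, and the para carbon is shielded by two benzyloxy groups; one equivalent at low temperature limits dibromination.

**Step 2**
Reactants: 2 3,5-bis(benzyloxy)-2-bromophenol
Product: 3 3,5-bis(benzyloxy)-2-methoxyphenol
Conditions: NaOMe (25% in MeOH, 6 equiv), CuBr (0.2 equiv), DMF, 110 °C; then aq HCl
Reagents that add atoms: sodium methoxide, C[O-].[Na+]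
Why: Copper-catalysed Ullmann-type methoxylation of an ortho-bromophenol, the reaction type that turns 5-bromovanillin into syringaldehyde; the neighbouring phenoxide binds copper and speeds the exchange, and benzyl ethers are inert to methoxide.

**Step 3**
Reactants: 4 4-(benzyloxy)-3-methoxybenzaldehyde
Product: 5 1-(benzyloxy)-4-(2,2-dibromoethenyl)-2-methoxybenzene
Conditions: CBr4, PPh3, CH2Cl2, 0 °C
Reagents that add atoms: carbon tetrabromide, BrC(Br)(Br)Br
Why: First stage of the Corey–Fuchs homologation (Wittig-type dibromoolefination), routine for electron-rich benzaldehydes; the benzyl and methyl ethers are untouched.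

**Step 4**
Reactants: 5 1-(benzyloxy)-4-(2,2-dibromoethenyl)-2-methoxybenzene
Product: 7 methyl 3-[4-(benzyloxy)-3-methoxyphenyl]prop-2-ynoate, via lithium acetylide 6 (not isolated)
Conditions: n-BuLi (2.1 equiv), THF, −78 °C; then ClCO2Me, −78 °C to rt
Reagents that add atoms: methyl chloroformate, COC(=O)Cl
Why: Second stage of the Corey–Fuchs reaction: bromine–lithium exchange, α-elimination with 1,2-hydrogen shift (Fritsch–Buttenberg–Wiechell type) and deprotonation give 6, which is C-acylated by the chloroformate.

**Step 5**
Reactants: 3 3,5-bis(benzyloxy)-2-methoxyphenol; 7 methyl 3-[4-(benzyloxy)-3-methoxyphenyl]prop-2-ynoate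
Product: 9 (Z)-3-[3,5-bis(benzyloxy)-2-methoxyphenoxy]-3-[4-(benzyloxy)-3-methoxyphenyl]prop-2-enoic acid, via methyl ester 8 (not isolated)
Conditions: K2CO3 (0.3 equiv), DMF, 80 °C; then 2 M aq NaOH, MeOH, 50 °C; then 1 M HCl
Reagents that add atoms: sodium hydroxide, [OH-].[Na+]
Why: Base-catalysed oxa-Michael addition of a phenoxide to an arylpropiolate forms O1–C2; anti addition should place the aryloxy group cis to the ester (Z), and the geometry is not critical because step 6 equilibrates it; saponification of the β-aryloxycinnamate then gives the acid.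

**Step 6**
Reactants: 9 (Z)-3-[3,5-bis(benzyloxy)-2-methoxyphenoxy]-3-[4-(benzyloxy)-3-methoxyphenyl]prop-2-enoic acid
Product: 11 5,7-bis(benzyloxy)-2-[4-(benzyloxy)-3-methoxyphenyl]-8-methoxy-4H-chromen-4-one, via mixed anhydride 10 (not isolated)
Conditions: (CF3CO)2O (3 equiv), CH2Cl2 (0.02 M), 0 °C to rt
Reagents that add atoms: none
Why: The anhydride converts 9 into the acyl trifluoroacetate 10, which reacts directly or after ionisation to an acylium ion stabilised by O1 and ring B as a vinylogous oxocarbenium ion; C4a attacks the acyl carbon and loss of a proton from the arenium ion gives the aromatic 4-pyranone. The reaction type is the intramolecular Friedel–Crafts acylation of β-aryloxyacrylic and β-aryloxycinnamic acids (Ruhemann-type chromone and flavone synthesis), run here with a mixed-anhydride activation that benzyl ethers tolerate. Ring C is closed at the C4–C4a carbon–carbon bond in a 6-exo-trig mode at the anhydride carbonyl (6-exo-dig if the free acylium ion is the electrophile). No stereocentre is formed. Regioselectivity is the point: O1 was fixed in step 5 and its ortho carbon C8 is blocked by OMe, so the three-atom tether reaches C4a only and the 8-methoxy chromone is the only one possible, while C6 is as electron-rich but para to O1 and out of reach, and high dilution holds back its intermolecular acylation. C4a is ortho to O1 and O5 and para to O7, so even this donor-stabilised, weakly electrophilic acyl cation meets a strong enough nucleophile. The closure needs the carboxyl group cis to the aryloxy group (Z), and any E isomer is fed in because the C2–C3 bond has single-bond character in the acylium ion and in C3-protonated 9. Closure of the E form onto ring B would give a strained five-membered indenone on the less activated ring and should not compete.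

**Step 7**
Reactants: 11 5,7-bis(benzyloxy)-2-[4-(benzyloxy)-3-methoxyphenyl]-8-methoxy-4H-chromen-4-one
Product: 13 5,7-bis(benzyloxy)-2-[4-(benzyloxy)-3-methoxyphenyl]-3-hydroxy-8-methoxy-4H-chromen-4-one, via flavone epoxide 12 (not isolated)
Conditions: DMDO (acetone solution), CH2Cl2, 0 °C to rt; then p-TsOH·H2O (cat.), CH2Cl2, rt
Reagents that add atoms: dimethyldioxirane, CC1(C)OO1
Why: Dioxirane epoxidation of the enol ether bond C2=C3 of a fully protected flavone, the established flavone-to-flavonol oxidation; acid opens 12 at C2 (cation stabilised by O1 and ring B) and loss of H3 restores the pyranone with the hydroxyl at C3; no free phenol or alkene is present to compete.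

**Step 8**
Reactants: 13 5,7-bis(benzyloxy)-2-[4-(benzyloxy)-3-methoxyphenyl]-3-hydroxy-8-methoxy-4H-chromen-4-one
Product: 15 3,5,7-triacetoxy-2-(4-acetoxy-3-methoxyphenyl)-8-methoxy-4H-chromen-4-one, via limocitrin 14 (not isolated)
Conditions: H2 (1 atm), 10% Pd/C, THF–MeOH, rt; filter, concentrate; then Ac2O, pyridine, DMAP (cat.), 50 °C
Reagents that add atoms: acetic anhydride, CC(=O)OC(C)=O
Why: Hydrogenolysis of three aryl benzyl ethers leaves the aromatic pyranone intact, and peracetylation with DMAP also covers the chelated 5-hydroxyl; both are routine flavonoid operations, placed before any alkene is present.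

**Step 9**
Reactants: 15 3,5,7-triacetoxy-2-(4-acetoxy-3-methoxyphenyl)-8-methoxy-4H-chromen-4-one
Product: 17 3,5-diacetoxy-2-(4-acetoxy-3-methoxyphenyl)-8-methoxy-7-[(3-methylbut-2-en-1-yl)oxy]-4H-chromen-4-one, via potassium phenoxide 16 (not isolated)
Conditions: prenyl bromide (1.3 equiv), K2CO3 (anhydrous, 1.5 equiv), acetone, reflux
Reagents that add atoms: 1-bromo-3-methylbut-2-ene (prenyl bromide), CC(C)=CCBr
Why: Alkylative displacement of the most activated acetate of a flavonol peracetate, known with methyl and benzyl halides; the 7-acetate is para to the C4a–C4=O unit, so its phenoxide is a vinylogous carboxylate and the best leaving group; carbonate cleaves it first and 16 is trapped at once by SN2 attack at the primary carbon of prenyl bromide.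

**Step 10**
Reactants: 17 3,5-diacetoxy-2-(4-acetoxy-3-methoxyphenyl)-8-methoxy-7-[(3-methylbut-2-en-1-yl)oxy]-4H-chromen-4-one
Product: 18 3,5-dihydroxy-2-(4-hydroxy-3-methoxyphenyl)-8-methoxy-7-[(3-methylbut-2-en-1-yl)oxy]-4H-chromen-4-one (target)
Conditions: NH3 (7 M in MeOH), 0 °C to rt, argon
Reagents that add atoms: none
Why: Ammonolysis of aryl and enol acetates, the usual mild deacetylation of flavonoids; the conditions are neither acidic, reductive nor oxidising, so the prenyl ether and both methyl ethers stay, and argon protects the free 3-hydroxy-4-pyranone.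

## Compound list

1 | 3,5-bis(benzyloxy)phenol | Oc1cc(OCc2ccccc2)cc(OCc2ccccc2)c1 | starting material
2 | 3,5-bis(benzyloxy)-2-bromophenol | Oc1cc(OCc2ccccc2)cc(OCc2ccccc2)c1Br | intermediate
3 | 3,5-bis(benzyloxy)-2-methoxyphenol | COc1c(O)cc(OCc2ccccc2)cc1OCc1ccccc1 | intermediate
4 | 4-(benzyloxy)-3-methoxybenzaldehyde | COc1cc(C=O)ccc1OCc1ccccc1 | starting material
5 | 1-(benzyloxy)-4-(2,2-dibromoethenyl)-2-methoxybenzene | COc1cc(C=C(Br)Br)ccc1OCc1ccccc1 | intermediate
6 | lithium [4-(benzyloxy)-3-methoxyphenyl]acetylide | [Li]C#Cc1ccc(OCc2ccccc2)c(OC)c1 | intermediate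
7 | methyl 3-[4-(benzyloxy)-3-methoxyphenyl]prop-2-ynoate | COC(=O)C#Cc1ccc(OCc2ccccc2)c(OC)c1 | intermediate
8 | methyl (Z)-3-[3,5-bis(benzyloxy)-2-methoxyphenoxy]-3-[4-(benzyloxy)-3-methoxyphenyl]prop-2-enoate | COC(=O)/C=C(\Oc1cc(OCc2ccccc2)cc(OCc2ccccc2)c1OC)c1ccc(OCc2ccccc2)c(OC)c1 | intermediate
9 | (Z)-3-[3,5-bis(benzyloxy)-2-methoxyphenoxy]-3-[4-(benzyloxy)-3-methoxyphenyl]prop-2-enoic acid | OC(=O)/C=C(\Oc1cc(OCc2ccccc2)cc(OCc2ccccc2)c1OC)c1ccc(OCc2ccccc2)c(OC)c1 | intermediate
10 | mixed anhydride of 9 with trifluoroacetic acid (Z) | FC(F)(F)C(=O)OC(=O)/C=C(\Oc1cc(OCc2ccccc2)cc(OCc2ccccc2)c1OC)c1ccc(OCc2ccccc2)c(OC)c1 | intermediate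
11 | 5,7-bis(benzyloxy)-2-[4-(benzyloxy)-3-methoxyphenyl]-8-methoxy-4H-chromen-4-one | COc1cc(-c2cc(=O)c3c(OCc4ccccc4)cc(OCc4ccccc4)c(OC)c3o2)ccc1OCc1ccccc1 | intermediate
12 | 2,3-epoxide of 11 (racemic; the cis fusion is the only one the three-membered ring allows) | O=C1c2c(OCc3ccccc3)cc(OCc3ccccc3)c(OC)c2OC2(c3ccc(OCc4ccccc4)c(OC)c3)OC12 | intermediate
13 | 5,7-bis(benzyloxy)-2-[4-(benzyloxy)-3-methoxyphenyl]-3-hydroxy-8-methoxy-4H-chromen-4-one | COc1cc(-c2oc3c(OC)c(OCc4ccccc4)cc(OCc4ccccc4)c3c(=O)c2O)ccc1OCc1ccccc1 | intermediate
14 | 3,5,7-trihydroxy-2-(4-hydroxy-3-methoxyphenyl)-8-methoxy-4H-chromen-4-one (limocitrin) | COc1cc(-c2oc3c(OC)c(O)cc(O)c3c(=O)c2O)ccc1O | intermediate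
15 | 3,5,7-triacetoxy-2-(4-acetoxy-3-methoxyphenyl)-8-methoxy-4H-chromen-4-one | COc1cc(-c2oc3c(OC)c(OC(C)=O)cc(OC(C)=O)c3c(=O)c2OC(C)=O)ccc1OC(C)=O | intermediate
16 | potassium 3,5-diacetoxy-2-(4-acetoxy-3-methoxyphenyl)-8-methoxy-4-oxo-4H-chromen-7-olate | COc1cc(-c2oc3c(OC)c([O-])cc(OC(C)=O)c3c(=O)c2OC(C)=O)ccc1OC(C)=O.[K+] | intermediate
17 | 3,5-diacetoxy-2-(4-acetoxy-3-methoxyphenyl)-8-methoxy-7-[(3-methylbut-2-en-1-yl)oxy]-4H-chromen-4-one | COc1cc(-c2oc3c(OC)c(OCC=C(C)C)cc(OC(C)=O)c3c(=O)c2OC(C)=O)ccc1OC(C)=O | intermediate
18 | 3,5-dihydroxy-2-(4-hydroxy-3-methoxyphenyl)-8-methoxy-7-[(3-methylbut-2-en-1-yl)oxy]-4H-chromen-4-one | COc1cc(-c2oc3c(OC)c(OCC=C(C)C)cc(O)c3c(=O)c2O)ccc1O | target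

## Step count and least certain steps

Total step count: 10.

Longest linear sequence: 8 steps (1, 2, 5, 6, 7, 8, 9, 10, from 1). Steps 3 and 4 form the two-step side branch from 4.

**Step 6 (key step).**
- Risk: the acyl cation is stabilised by O1 and ring B and may be too weak an electrophile, so the reaction could stall at the mixed anhydride.
- Forcing it with stronger acid invites three processes: loss or migration of benzyl groups on the very electron-rich ring A, protonation of the enol ether at C3 with cleavage of O1–C2, and decarboxylation.
- Fallback: it gives up the carbon–carbon closure but keeps its regiochemical logic (free O1, a single free ortho carbon).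
- It sets out from 3. Magnesium-mediated ortho-formylation (MgCl2, Et3N, paraformaldehyde, MeCN, reflux; Casnati–Skattebøl conditions) can strike only C4a and should give 4,6-bis(benzyloxy)-2-hydroxy-3-methoxybenzaldehyde F1.
- Addition of two equivalents of acetylide 6 gives the racemic propargylic alcohol F2, and MnO2 in CH2Cl2 oxidises it to the 2-hydroxyaryl ynone F3.
- Amine-catalysed 6-endo-dig oxa-Michael cyclisation (DMAP, DMF) closes ring C at O1–C2 and comes back to the route at 11.

**Step 5.**
- Risk: slow addition, because the ynoate is deactivated by the donor-substituted ring B and the phenoxide is flanked by a methoxy group.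
- At higher temperature, attack through the ring carbon of the phenoxide may compete, leading towards 4-arylcoumarins.
- During saponification, hydroxide may add at C2 with expulsion of the phenoxide.
- Fallback: it replaces the conjugate addition by a metal-catalysed vinyl carbon–oxygen coupling and sets out from 7.
- Hydroiodination (NaI, AcOH, 80 °C, anti addition) gives methyl (Z)-3-[4-(benzyloxy)-3-methoxyphenyl]-3-iodoprop-2-enoate F4.
- F4 is coupled with 3 under Ullmann-type conditions (CuI, N,N-dimethylglycine, Cs2CO3, dioxane, 90 °C) with retention of geometry. It comes back at 8, which is saponified as in step 5.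

**Step 2.**
- Risk: slow exchange and hydrodebromination at an electron-rich bromide with two ortho substituents. Some para bromination in step 1 would add an isomer problem.
- Fallback: it installs the oxygen by directed metalation, bypasses both steps, and sets out from 1.
- MOMCl and i-Pr2NEt give 1,3-bis(benzyloxy)-5-(methoxymethoxy)benzene F5.
- Lithiation next to the acetal oxygen (n-BuLi, THF, 0 °C; the two such sites are equivalent), trapping with B(OMe)3 and oxidation with H2O2/NaOH give 2,4-bis(benzyloxy)-6-(methoxymethoxy)phenol F6.
- MeI/K2CO3 gives 1,5-bis(benzyloxy)-2-methoxy-3-(methoxymethoxy)benzene F7, and HCl in MeOH removes the acetal and comes back at 3.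

**Step 9.**
- Risk: loss of a second acetate (O4' or the enol acetate at O3) with double prenylation, or acetyl migration between oxygens under carbonate. The 8-methoxy group also crowds the 7-acetate.
- Fallback: it separates the two events and makes the ether under neutral conditions, setting out from 15.
- Thiophenol and imidazole in NMP at 0 °C remove the 7-acetate chemoselectively to give 3,5-diacetoxy-2-(4-acetoxy-3-methoxyphenyl)-7-hydroxy-8-methoxy-4H-chromen-4-one F8.
- Mitsunobu etherification with 3-methylbut-2-en-1-ol (PPh3, DIAD, THF, 0 °C) comes back at 17.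

**Step 7.**
- Risk: incomplete epoxidation of a hindered, conjugated enol ether, or over-oxidation of the electron-rich rings and benzylic positions when excess oxidant is used.
- Fallback: it replaces electrophilic oxidation by deprotonation and sets out from 11.
- Lithiation at C3 with LDA (THF, −78 °C) and trapping with B(OMe)3 give the dimethyl flavon-3-ylboronate F9, whose oxidation with H2O2/AcOH comes back at 13.

## Further compounds

F1 | step 6 | 4,6-bis(benzyloxy)-2-hydroxy-3-methoxybenzaldehyde | COc1c(O)c(C=O)c(OCc2ccccc2)cc1OCc1ccccc1
F2 | step 6 | 1-[4,6-bis(benzyloxy)-2-hydroxy-3-methoxyphenyl]-3-[4-(benzyloxy)-3-methoxyphenyl]prop-2-yn-1-ol (racemic) | COc1c(O)c(C(O)C#Cc2ccc(OCc3ccccc3)c(OC)c2)c(OCc2ccccc2)cc1OCc1ccccc1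
F3 | step 6 | 1-[4,6-bis(benzyloxy)-2-hydroxy-3-methoxyphenyl]-3-[4-(benzyloxy)-3-methoxyphenyl]prop-2-yn-1-one | COc1c(O)c(C(=O)C#Cc2ccc(OCc3ccccc3)c(OC)c2)c(OCc2ccccc2)cc1OCc1ccccc1
F4 | step 5 | methyl (Z)-3-[4-(benzyloxy)-3-methoxyphenyl]-3-iodoprop-2-enoate | COC(=O)/C=C(\I)c1ccc(OCc2ccccc2)c(OC)c1
F5 | step 2 | 1,3-bis(benzyloxy)-5-(methoxymethoxy)benzene | COCOc1cc(OCc2ccccc2)cc(OCc2ccccc2)c1
F6 | step 2 | 2,4-bis(benzyloxy)-6-(methoxymethoxy)phenol | COCOc1cc(OCc2ccccc2)cc(OCc2ccccc2)c1O
F7 | step 2 | 1,5-bis(benzyloxy)-2-methoxy-3-(methoxymethoxy)benzene | COCOc1cc(OCc2ccccc2)cc(OCc2ccccc2)c1OC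
F8 | step 9 | 3,5-diacetoxy-2-(4-acetoxy-3-methoxyphenyl)-7-hydroxy-8-methoxy-4H-chromen-4-one | COc1cc(-c2oc3c(OC)c(O)cc(OC(C)=O)c3c(=O)c2OC(C)=O)ccc1OC(C)=O
F9 | step 7 | dimethyl {5,7-bis(benzyloxy)-2-[4-(benzyloxy)-3-methoxyphenyl]-8-methoxy-4-oxo-4H-chromen-3-yl}boronate | COB(OC)c1c(-c2ccc(OCc3ccccc3)c(OC)c2)oc2c(OC)c(OCc3ccccc3)cc(OCc3ccccc3)c2c1=O
A1 | alternative 1 | (E)-1-[4,6-bis(benzyloxy)-2-hydroxy-3-methoxyphenyl]-3-[4-(benzyloxy)-3-methoxyphenyl]prop-2-en-1-one | COc1cc(/C=C/C(=O)c2c(O)c(OC)c(OCc3ccccc3)cc2OCc2ccccc2)ccc1OCc1ccccc1
A2 | alternative 1 | 1-[4,6-bis(benzyloxy)-2-hydroxy-3-methoxyphenyl]ethan-1-one | COc1c(O)c(C(C)=O)c(OCc2ccccc2)cc1OCc1ccccc1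
A3 | alternative 2 | 2-(benzyloxy)-1-[4,6-bis(benzyloxy)-2-hydroxy-3-methoxyphenyl]-3-[4-(benzyloxy)-3-methoxyphenyl]propane-1,3-dione (racemic, enolisable) | COc1cc(C(=O)C(OCc2ccccc2)C(=O)c2c(O)c(OC)c(OCc3ccccc3)cc2OCc2ccccc2)ccc1OCc1ccccc1
A4 | alternative 3 | 3,5,7-tris(benzyloxy)-8-methoxy-4H-chromen-4-one | COc1c(OCc2ccccc2)cc(OCc2ccccc2)c2c(=O)c(OCc3ccccc3)coc12
A5 | alternative 3 | [4-(benzyloxy)-3-methoxyphenyl]boronic acid | OB(O)c1ccc(OCc2ccccc2)c(OC)c1
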